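**Retrosynthetic overview**
- Target ⇐ last-step epoxidation of the 1(10)-alkene, after Yamaguchi esterification at C8 with a pre-formed (2S,3R)-epoxy acid (Sharpless epoxidation of tiglyl alcohol) and isovalerylation at C3.
- α-Methylene lactone ⇐ C6 ketone reduction/lactonization and Eschenmoser methylenation of a ten-membered keto ester.
- Key step, with no macrocyclization: anionic oxy-Cope ring expansion of a 1-[(Z)-2-alkoxyvinyl]-6-isopropenylcyclohex-2-enol with in-flask enolate alkylation. One pot is meant to give the ten-membered ring, the 4Z alkene (from the cyclohexene), the 1(10)E alkene (chair), C8 (chirality transfer from C1) and C7.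
- Carbinol ⇐ (Z)-2-(PMB-oxy)vinyllithium + 4-silyloxy-isopiperitenone ⇐ (S)-carvone (Luche reduction, directed epoxidation, selenide transposition, oxidative transposition).
- Ring order: cyclohexene (chiral pool) → ten-membered carbocycle ([3,3] ring expansion) → γ-lactone → ring oxirane last; the side-chain oxirane is made separately.

Assumption: ring positions of all intermediates carry the germacrane numbering of the target (C1–C10 ring, C11–C13 lactone carbons, C14 on C10, C15 on C4); (S)-(+)-carvone, 4-methoxybenzyl alcohol and (E)-2-methylbut-2-en-1-ol are taken as commercial.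

**Step 1**
Reactants: 1 (S)-(+)-carvone
Product: 2 (1S,5S)-cis-carveol
Conditions: NaBH4, CeCl3·7H2O, MeOH, −78 → 0 °C
Reagents that add atoms: none
Why: Luche 1,2-reduction; axial hydride delivery to the half-chair with equatorial isopropenyl gives the alcohol cis to isopropenyl, which sets the future C3–O centre (S).

**Step 2**
Reactants: 2 (1S,5S)-cis-carveol
Product: 3 (1S,2S,4R,6R)-1-methyl-4-(prop-1-en-2-yl)-7-oxabicyclo[4.1.0]heptan-2-ol
Conditions: VO(acac)2 (2 mol %), t-BuOOH, PhMe, 0 → 23 °C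
Reagents that add atoms: tert-butyl hydroperoxide, CC(C)(C)OO
Why: hydroxyl-directed vanadium-catalysed epoxidation (Sharpless–Michaelson type) places the oxirane syn to the OH and spares the isopropenyl alkene; both oxirane centres are temporary.

**Step 3**
Reactants: 3 epoxy alcohol
Product: 4 tert-butyldimethylsilyl ether of 3
Conditions: TBSCl, imidazole, DMF, 23 °C
Reagents that add atoms: tert-butyldimethylsilyl chloride, CC(C)(C)[Si](C)(C)Cl
Why: standard silylation of the secondary alcohol; no stereocentre is touched.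

**Step 4**
Reactants: 4 silyl ether epoxide
Product: 7 (1R,4R,6S)-6-[(tert-butyldimethylsilyl)oxy]-1-methyl-4-(prop-1-en-2-yl)cyclohex-2-en-1-ol, via hydroxy selenide 5 (not isolated), via selenoxide 6 (not isolated)
Conditions: (PhSe)2, NaBH4, EtOH, 78 °C; then 30% H2O2, THF, 0 → 23 °C
Reagents that add atoms: none
Why: Sharpless–Lauer epoxide-to-allylic-alcohol transposition; PhSe− opens the oxirane by SN2 at the secondary carbon C5 in the trans-diaxial (Fürst–Plattner) sense with both ring substituents equatorial, and selenoxide syn-elimination can only go toward C6.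

**Step 5**
Reactants: 7 tertiary allylic alcohol
Product: 10 (4S,6S)-4-[(tert-butyldimethylsilyl)oxy]-3-methyl-6-(prop-1-en-2-yl)cyclohex-2-en-1-one, via tertiary chlorochromate ester 8 (not isolated), via transposed chlorochromate ester 9 (not isolated)
Conditions: [C5H5NH][CrO3Cl] (pyridinium chlorochromate), 4 Å MS, CH2Cl2, 23 °C
Reagents that add atoms: pyridinium chlorochromate, [O-][Cr](=O)(=O)Cl.c1cc[nH+]cc1
Why: Dauben–Michno (Babler) oxidative 1,3-transposition; the tertiary chromate undergoes a [3,3] shift to the secondary allylic chromate, which is oxidised to the enone, and the C1 and C3 centres are untouched.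

**Step 6**
Reactants: 11 4-methoxybenzyl alcohol
Product: 12 4-methoxybenzyl vinyl ether
Conditions: Pd(OAc)2 (cat.), 1,10-phenanthroline (cat.), ethyl vinyl ether (excess), CH2Cl2, 23 °C
Reagents that add atoms: ethyl vinyl ether, C=COCC
Why: divalent-palladium-catalysed transfer vinylation (transetherification) of a primary alcohol, driven by excess vinyl ether.

**Step 7**
Reactants: 12 4-methoxybenzyl vinyl ether
Product: 14 (Z)-2-bromovinyl 4-methoxybenzyl ether, via 1,2-dibromoethyl ether 13 (not isolated)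
Conditions: Br2, CH2Cl2, −78 °C; then i-Pr2NEt, −78 → 40 °C
Reagents that add atoms: bromine, BrBr
Why: bromine addition to the enol ether then amine-induced dehydrobromination; 2-halovinyl ethers form mainly as the Z isomer (cis effect), and the minor E isomer is removed by chromatography.

**Step 8**
Reactants: 14 (Z)-2-bromovinyl 4-methoxybenzyl ether; 10 enone
Product: 16 (1S,4S,6S)-4-[(tert-butyldimethylsilyl)oxy]-1-{(Z)-2-[(4-methoxybenzyl)oxy]ethenyl}-3-methyl-6-(prop-1-en-2-yl)cyclohex-2-en-1-ol, via (Z)-alkoxyvinyllithium 15 (not isolated)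
Conditions: 14, t-BuLi (2 equiv), Et2O, −78 °C; then 10, THF, −78 °C; then H2O
Reagents that add atoms: none
Why: Br–Li exchange keeps the Z geometry (O→Li chelation) and the alkenyllithium adds 1,2 to the enone anti to the adjacent equatorial isopropenyl group (equatorial attack), giving the trans-1,2-dialkenyl carbinol; this carbinol centre is consumed in step 9.

**Step 9**
Reactants: 16 dialkenyl carbinol
Product: 19 ethyl 2-[(1R,2R,4E,7S,8Z)-7-[(tert-butyldimethylsilyl)oxy]-2-[(4-methoxybenzyl)oxy]-4,8-dimethyl-10-oxocyclodeca-4,8-dien-1-yl]acetate, via potassium alkoxide 17 (not isolated), via potassium enolate 18 (not isolated)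
Conditions: KN(SiMe3)2 (1.1 equiv), THF, −78 → 23 °C; then ICH2CO2Et, −78 → −40 °C
Reagents that add atoms: ethyl iodoacetate, CCOC(=O)CI
Why: Proposed new method: anionic oxy-Cope ring expansion whose migrating terminus carries a (Z)-alkoxy group (closest known type: potassium-alkoxide oxy-Cope of isopiperitenone-derived 1,2-dialkenylcyclohexenols with in-flask enolate alkylation); in the K+-bridged chair transition state (ring bonds equatorial, alkoxide and OPMB syn-axial) C9 bonds to one face of the Z-enol ether so that the C1 centre is traded for C8 (R), the new alkene is 1(10)E and the cyclohexene alkene stays 4Z, and the K+ chelate between enolate oxygen and C8 ether oxygen holds the C8–O bond in the nodal plane of the enolate (no E1cB) while ethyl iodoacetate attacks C7 on the outer face anti to C9 (7R).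

**Step 10**
Reactants: 19 keto ester
Product: 21 (3aR,4R,6E,9S,10Z,11aR)-9-[(tert-butyldimethylsilyl)oxy]-4-[(4-methoxybenzyl)oxy]-6,10-dimethyl-3a,4,5,8,9,11a-hexahydrocyclodeca[b]furan-2(3H)-one, via hydroxy ester 20 (not isolated)
Conditions: NaBH4, CeCl3·7H2O, MeOH, −78 °C; then PPTS (cat.), CH2Cl2, 23 °C
Reagents that add atoms: none
Why: Luche 1,2-reduction then acid-catalysed lactonization; hydride attacks the outer face of the C6 carbonyl in the conformer that has H7 eclipsing C=O and the acetate arm outside, giving the 6R (6α) alcohol trans to the C7 arm, which closes the trans-fused γ-lactone.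

**Step 11**
Reactants: 21 lactone
Product: 23 3-[(dimethylamino)methyl] derivative of 21 (C11 epimers), via lithium lactone enolate 22 (not isolated)
Conditions: LiN(iPr)2, THF, −78 °C; then CH2=NMe2+ I−, −78 → 0 °C
Reagents that add atoms: N,N-dimethylmethyleneiminium iodide (Eschenmoser's salt), C=[N+](C)C.[I-]
Why: Mannich reaction of the lactone enolate with Eschenmoser's salt; the new C11 centre is destroyed in step 12.

**Step 12**
Reactants: 23 Mannich base
Product: 25 (3aR,4R,6E,9S,10Z,11aR)-9-[(tert-butyldimethylsilyl)oxy]-4-[(4-methoxybenzyl)oxy]-6,10-dimethyl-3-methylidene-3a,4,5,8,9,11a-hexahydrocyclodeca[b]furan-2(3H)-one, via trimethylammonium iodide 24 (not isolated)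
Conditions: MeI, MeOH, 23 °C; then aq NaHCO3, EtOAc, 23 °C
Reagents that add atoms: none
Why: N-quaternisation then E1cB (Hofmann-type) loss of trimethylamine gives the α-methylene-γ-lactone without touching C6, C7 or C8.

**Step 13**
Reactants: 25 α-methylene lactone
Product: 26 (3aR,4R,6E,9S,10Z,11aR)-9-hydroxy-4-[(4-methoxybenzyl)oxy]-6,10-dimethyl-3-methylidene-3a,4,5,8,9,11a-hexahydrocyclodeca[b]furan-2(3H)-one
Conditions: HF·pyridine, pyridine/THF, 0 → 23 °C
Reagents that add atoms: none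
Why: buffered fluoride desilylation frees the C3 alcohol and leaves the PMB ether and the Michael acceptor intact; it is done before any oxirane is present.

**Step 14**
Reactants: 26 C3 alcohol
Product: 27 (3aR,4R,6E,9S,10Z,11aR)-4-[(4-methoxybenzyl)oxy]-6,10-dimethyl-3-methylidene-2-oxo-2,3,3a,4,5,8,9,11a-octahydrocyclodeca[b]furan-9-yl 3-methylbutanoate
Conditions: isovaleryl chloride, pyridine, DMAP (cat.), CH2Cl2, 0 °C
Reagents that add atoms: 3-methylbutanoyl chloride, CC(C)CC(=O)Cl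
Why: DMAP-catalysed acylation of the allylic C3 alcohol with retention.

**Step 15**
Reactants: 27 isovalerate
Product: 28 (3aR,4R,6E,9S,10Z,11aR)-4-hydroxy-6,10-dimethyl-3-methylidene-2-oxo-2,3,3a,4,5,8,9,11a-octahydrocyclodeca[b]furan-9-yl 3-methylbutanoate
Conditions: DDQ, CH2Cl2/pH 7 buffer (10:1), 0 → 23 °C
Reagents that add atoms: none
Why: oxidative cleavage of the PMB ether by DDQ under neutral conditions; the alkenes, the ester and the lactone are inert.

**Step 16**
Reactants: 29 (E)-2-methylbut-2-en-1-ol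
Product: 30 [(2R,3R)-2,3-dimethyloxiran-2-yl]methanol
Conditions: Ti(OiPr)4 (10 mol %), D-(−)-diethyl tartrate (12 mol %), t-BuOOH, 4 Å MS, CH2Cl2, −20 °C
Reagents that add atoms: tert-butyl hydroperoxide, CC(C)(C)OO
Why: Katsuki–Sharpless asymmetric epoxidation; the D-(−)-tartrate catalyst delivers oxygen to the face that gives the (2R,3R)-epoxy alcohol from this E-allylic alcohol, setting both side-chain centres.

**Step 17**
Reactants: 30 epoxy alcohol
Product: 32 (2S,3R)-2,3-dimethyloxirane-2-carboxylic acid, via epoxy aldehyde 31 (not isolated)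
Conditions: RuCl3·3H2O (2 mol %), NaIO4, CCl4/MeCN/H2O, 0 → 23 °C
Reagents that add atoms: water, O
Why: RuO4-type (Sharpless) oxidation of the primary alcohol through the aldehyde hydrate to the acid; the oxirane centres are untouched (C2 becomes S only through a priority change).

**Step 18**
Reactants: 28 C8 alcohol; 32 epoxy acid
Product: 34 (3aR,4R,6E,9S,10Z,11aR)-6,10-dimethyl-9-[(3-methylbutanoyl)oxy]-3-methylidene-2-oxo-2,3,3a,4,5,8,9,11a-octahydrocyclodeca[b]furan-4-yl (2S,3R)-2,3-dimethyloxirane-2-carboxylate, via mixed anhydride 33 (not isolated)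
Conditions: 32, 2,4,6-trichlorobenzoyl chloride, Et3N, PhMe, 23 °C; then 28, DMAP, PhMe, 23 → 40 °C
Reagents that add atoms: none
Why: Yamaguchi esterification; DMAP transfers the glycidic acyl group from the mixed anhydride to the hindered C8 alcohol with retention at C8 and without opening the oxirane.

**Step 19**
Reactants: 34 diester diene
Product: 35 target, (1R,3S,6R,7R,8R,10R)-1,10-epoxy-3-(3-methylbutanoyloxy)-8-{[(2S,3R)-2,3-dimethyloxirane-2-carbonyl]oxy}germacra-4(Z),11(13)-dien-12,6-olide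
Conditions: mCPBA, NaHCO3, CH2Cl2, −20 → 0 °C
Reagents that add atoms: 3-chloroperoxybenzoic acid, OOC(=O)c1cccc(Cl)c1
Why: Prilezhaev epoxidation; only the 1(10) alkene is electron-rich enough (the 4,5-alkene is deactivated by two allylic acyloxy groups, the 11(13)-alkene is conjugated), and the peracid attacks the outer face of the E-alkene in the ring conformer with C14 on the β face, giving the 1β,10α (1R,10R) oxirane.

**Compound list**
1 | (S)-(+)-carvone, (5S)-2-methyl-5-(prop-1-en-2-yl)cyclohex-2-en-1-one | CC1=CC[C@@H](CC1=O)C(C)=C | starting material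
2 | (1S,5S)-cis-carveol | CC1=CC[C@@H](C[C@@H]1O)C(C)=C | intermediate
3 | (1S,2S,4R,6R)-1-methyl-4-(prop-1-en-2-yl)-7-oxabicyclo[4.1.0]heptan-2-ol (oxirane cis to OH and to isopropenyl) | O[C@H]1C[C@@H](C(C)=C)C[C@H]2O[C@@]12C | intermediate
4 | tert-butyldimethylsilyl ether of 3 | CC(C)(C)[Si](C)(C)O[C@H]1C[C@@H](C(C)=C)C[C@H]2O[C@@]12C | intermediate
5 | hydroxy selenide: tertiary OH at C4 (cis to OTBS and isopropenyl), PhSe at C5 trans to that OH | CC(C)(C)[Si](C)(C)O[C@H]1C[C@@H](C(C)=C)C[C@H]([Se]c2ccccc2)[C@@]1(C)O | intermediate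
6 | selenoxide of 5 (configuration at Se undefined) | CC(C)(C)[Si](C)(C)O[C@H]1C[C@@H](C(C)=C)C[C@H]([Se](=O)c2ccccc2)[C@@]1(C)O | intermediate
7 | (1R,4R,6S)-6-[(tert-butyldimethylsilyl)oxy]-1-methyl-4-(prop-1-en-2-yl)cyclohex-2-en-1-ol | CC(C)(C)[Si](C)(C)O[C@H]1C[C@@H](C(C)=C)C=C[C@@]1(C)O | intermediate
8 | tertiary chlorochromate ester of 7 | CC(C)(C)[Si](C)(C)O[C@H]1C[C@@H](C(C)=C)C=C[C@@]1(C)O[Cr](=O)(=O)Cl | intermediate
9 | transposed secondary allylic chlorochromate ester (O on C6, alkene C4=C5) | CC(C)(C)[Si](C)(C)O[C@H]1C[C@@H](C(C)=C)[C@@H](O[Cr](=O)(=O)Cl)C=C1C | intermediate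
10 | (4S,6S)-4-[(tert-butyldimethylsilyl)oxy]-3-methyl-6-(prop-1-en-2-yl)cyclohex-2-en-1-one | CC(C)(C)[Si](C)(C)O[C@H]1C[C@@H](C(C)=C)C(=O)C=C1C | intermediate
11 | 4-methoxybenzyl alcohol | COc1ccc(CO)cc1 | starting material
12 | 4-methoxybenzyl vinyl ether | C=COCc1ccc(OC)cc1 | intermediate
13 | 1,2-dibromoethyl 4-methoxybenzyl ether (racemic) | BrCC(Br)OCc1ccc(OC)cc1 | intermediate
14 | (Z)-2-bromovinyl 4-methoxybenzyl ether | Br/C=C\OCc1ccc(OC)cc1 | intermediate
15 | (Z)-2-[(4-methoxybenzyl)oxy]vinyllithium | [Li]/C=C\OCc1ccc(OC)cc1 | intermediate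
16 | (1S,4S,6S)-4-[(tert-butyldimethylsilyl)oxy]-1-{(Z)-2-[(4-methoxybenzyl)oxy]ethenyl}-3-methyl-6-(prop-1-en-2-yl)cyclohex-2-en-1-ol (alkenyl groups trans) | CC(C)(C)[Si](C)(C)O[C@H]1C[C@@H](C(C)=C)[C@](O)(/C=C\OCc2ccc(OC)cc2)C=C1C | intermediate
17 | potassium alkoxide of 16 | [K+].CC(C)(C)[Si](C)(C)O[C@H]1C[C@@H](C(C)=C)[C@]([O-])(/C=C\OCc2ccc(OC)cc2)C=C1C | intermediate
18 | potassium enolate of the ring-expanded ketone (C6–O−, C6=C7; 8R, 3S, 4Z, 1(10)E) | [K+].C/C1=C/C([O-])=C/[C@H](OCc2ccc(OC)cc2)C/C(C)=C/C[C@@H]1O[Si](C)(C)C(C)(C)C | intermediate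
19 | ethyl 2-[(1R,2R,4E,7S,8Z)-7-[(tert-butyldimethylsilyl)oxy]-2-[(4-methoxybenzyl)oxy]-4,8-dimethyl-10-oxocyclodeca-4,8-dien-1-yl]acetate | CCOC(=O)C[C@@H]1[C@H](OCc2ccc(OC)cc2)C/C(C)=C/C[C@H](O[Si](C)(C)C(C)(C)C)/C(C)=C\C1=O | intermediate
20 | ethyl 2-[(1S,2R,4E,7S,8Z,10R)-7-[(tert-butyldimethylsilyl)oxy]-10-hydroxy-2-[(4-methoxybenzyl)oxy]-4,8-dimethylcyclodeca-4,8-dien-1-yl]acetate (6α-alcohol) | CCOC(=O)C[C@@H]1[C@H](OCc2ccc(OC)cc2)C/C(C)=C/C[C@H](O[Si](C)(C)C(C)(C)C)/C(C)=C\[C@H]1O | intermediate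
21 | (3aR,4R,6E,9S,10Z,11aR)-9-[(tert-butyldimethylsilyl)oxy]-4-[(4-methoxybenzyl)oxy]-6,10-dimethyl-3a,4,5,8,9,11a-hexahydrocyclodeca[b]furan-2(3H)-one | O=C1C[C@@H]2[C@H](OCc3ccc(OC)cc3)C/C(C)=C/C[C@H](O[Si](C)(C)C(C)(C)C)/C(C)=C\[C@H]2O1 | intermediate
22 | lithium enolate of 21 | [Li+].[O-]C1=C[C@@H]2[C@H](OCc3ccc(OC)cc3)C/C(C)=C/C[C@H](O[Si](C)(C)C(C)(C)C)/C(C)=C\[C@H]2O1 | intermediate
23 | 3-[(dimethylamino)methyl] derivative of 21 (C11 epimers) | O=C1C(CN(C)C)[C@@H]2[C@H](OCc3ccc(OC)cc3)C/C(C)=C/C[C@H](O[Si](C)(C)C(C)(C)C)/C(C)=C\[C@H]2O1 | intermediate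
24 | trimethylammonium iodide of 23 | [I-].O=C1C(C[N+](C)(C)C)[C@@H]2[C@H](OCc3ccc(OC)cc3)C/C(C)=C/C[C@H](O[Si](C)(C)C(C)(C)C)/C(C)=C\[C@H]2O1 | intermediate
25 | (3aR,4R,6E,9S,10Z,11aR)-9-[(tert-butyldimethylsilyl)oxy]-4-[(4-methoxybenzyl)oxy]-6,10-dimethyl-3-methylidene-3a,4,5,8,9,11a-hexahydrocyclodeca[b]furan-2(3H)-one | O=C1C(=C)[C@@H]2[C@H](OCc3ccc(OC)cc3)C/C(C)=C/C[C@H](O[Si](C)(C)C(C)(C)C)/C(C)=C\[C@H]2O1 | intermediate
26 | (3aR,4R,6E,9S,10Z,11aR)-9-hydroxy-4-[(4-methoxybenzyl)oxy]-6,10-dimethyl-3-methylidene-3a,4,5,8,9,11a-hexahydrocyclodeca[b]furan-2(3H)-one | O=C1C(=C)[C@@H]2[C@H](OCc3ccc(OC)cc3)C/C(C)=C/C[C@H](O)/C(C)=C\[C@H]2O1 | intermediate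
27 | (3aR,4R,6E,9S,10Z,11aR)-4-[(4-methoxybenzyl)oxy]-6,10-dimethyl-3-methylidene-2-oxo-2,3,3a,4,5,8,9,11a-octahydrocyclodeca[b]furan-9-yl 3-methylbutanoate | O=C1C(=C)[C@@H]2[C@H](OCc3ccc(OC)cc3)C/C(C)=C/C[C@H](OC(=O)CC(C)C)/C(C)=C\[C@H]2O1 | intermediate
28 | (3aR,4R,6E,9S,10Z,11aR)-4-hydroxy-6,10-dimethyl-3-methylidene-2-oxo-2,3,3a,4,5,8,9,11a-octahydrocyclodeca[b]furan-9-yl 3-methylbutanoate | O=C1C(=C)[C@@H]2[C@H](O)C/C(C)=C/C[C@H](OC(=O)CC(C)C)/C(C)=C\[C@H]2O1 | intermediate
29 | (E)-2-methylbut-2-en-1-ol (tiglyl alcohol) | C/C=C(\C)CO | starting material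
30 | [(2R,3R)-2,3-dimethyloxiran-2-yl]methanol | OC[C@@]1(C)O[C@@H]1C | intermediate
31 | (2S,3R)-2,3-dimethyloxirane-2-carbaldehyde | O=C[C@@]1(C)O[C@@H]1C | intermediate
32 | (2S,3R)-2,3-dimethyloxirane-2-carboxylic acid | OC(=O)[C@@]1(C)O[C@@H]1C | intermediate
33 | (2S,3R)-2,3-dimethyloxirane-2-carboxylic 2,4,6-trichlorobenzoic anhydride | O=C(OC(=O)[C@@]1(C)O[C@@H]1C)c1c(Cl)cc(Cl)cc1Cl | intermediate
34 | (3aR,4R,6E,9S,10Z,11aR)-6,10-dimethyl-9-[(3-methylbutanoyl)oxy]-3-methylidene-2-oxo-2,3,3a,4,5,8,9,11a-octahydrocyclodeca[b]furan-4-yl (2S,3R)-2,3-dimethyloxirane-2-carboxylate | O=C1C(=C)[C@@H]2[C@H](OC(=O)[C@@]3(C)O[C@@H]3C)C/C(C)=C/C[C@H](OC(=O)CC(C)C)/C(C)=C\[C@H]2O1 | intermediate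
35 | CNP0167461.3: (1R,3S,6R,7R,8R,10R)-1β,10α-epoxy-3β-(3-methylbutanoyloxy)-8β-{[(2S,3R)-2,3-dimethyloxirane-2-carbonyl]oxy}germacra-4(Z),11(13)-dien-12,6α-olide | C=C1C(=O)O[C@@H]2/C=C(/C)[C@@H](OC(=O)CC(C)C)C[C@H]3O[C@]3(C)C[C@@H](OC(=O)[C@@]3(C)O[C@@H]3C)[C@@H]12 | target

**Step count**
Total: 19 steps. Longest linear sequence: 15 steps (steps 1–5, 8–15, 18, 19, from (S)-carvone).

**Steps most likely to fail, with fallbacks**

Step 9 (oxy-Cope/alkylation). Risks: β-elimination of the C8 ether from enolate 18, a competing boat pathway that would invert C8, and poor facial control at C7. The fallback sets out from 16 and comes back at 19. Silylate 16 (N-(trimethylsilyl)imidazole, CH2Cl2, 23 °C) to the trimethylsilyl ether F1. Run the rearrangement as a neutral thermal siloxy-Cope (o-xylene, 160 °C, base-washed sealed tube) to the ring-expanded trimethylsilyl enol ether F2, so that no free enolate exists during the slow step. Then release the lithium enolate F3 at low temperature (MeLi, THF, −20 °C) and alkylate its Li+ chelate with ethyl iodoacetate (DMPU, −78 °C) to reach 19.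

Step 10 (C6 reduction). Risk: hydride may attack the other face and give mainly the 6β-alcohol. The fallback sets out from 19 and comes back at 21, and corrects the centre instead of controlling it. The reduction product, the 6-epi hydroxy ester F4, is closed (PPTS) to the cis-fused 6-epi lactone F5. This is opened (LiOH, THF/H2O, then pH 5 at 0 °C) to the 6-epi hydroxy acid F6. Mitsunobu lactonization (PPh3, DIAD, PhMe, 0 °C) then lets the carboxylate displace the activated allylic C6 oxygen with inversion, which gives 21.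

Step 19 (last epoxidation). Risk: the face selectivity rests only on ring conformation, and the product carries an acid-sensitive glycidic ester. The fallback sets out from 28 and comes back at 35. The epoxidation is moved ahead of the last esterification and made reagent-controlled: Shi epoxidation (D-fructose-derived Shi ketone, KHSO5, K2CO3, MeCN/dimethoxymethane/H2O, 0 °C), whose spiro transition state gives (R,R)-oxiranes from E-trisubstituted alkenes, converts 28 into the 1β,10α-epoxy alcohol F7. Yamaguchi esterification of F7 with 33 (from 32, as in step 18) then gives 35 directly.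

**Further compounds**
F1 | step 9 | trimethylsilyl ether of 16 | CC(C)(C)[Si](C)(C)O[C@H]1C[C@@H](C(C)=C)[C@](O[Si](C)(C)C)(/C=C\OCc2ccc(OC)cc2)C=C1C
F2 | step 9 | ring-expanded trimethylsilyl enol ether (C6–OSiMe3, C6=C7) | C/C1=C/C(O[Si](C)(C)C)=C/[C@H](OCc2ccc(OC)cc2)C/C(C)=C/C[C@@H]1O[Si](C)(C)C(C)(C)C
F3 | step 9 | lithium enolate (lithium analogue of 18) | [Li+].C/C1=C/C([O-])=C/[C@H](OCc2ccc(OC)cc2)C/C(C)=C/C[C@@H]1O[Si](C)(C)C(C)(C)C
F4 | step 10 | 6-epi hydroxy ester (6S epimer of 20) | CCOC(=O)C[C@@H]1[C@H](OCc2ccc(OC)cc2)C/C(C)=C/C[C@H](O[Si](C)(C)C(C)(C)C)/C(C)=C\[C@@H]1O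
F5 | step 10 | 6-epi lactone (cis-fused, 11aS epimer of 21) | O=C1C[C@@H]2[C@H](OCc3ccc(OC)cc3)C/C(C)=C/C[C@H](O[Si](C)(C)C(C)(C)C)/C(C)=C\[C@@H]2O1
F6 | step 10 | 6-epi hydroxy acid | OC(=O)C[C@@H]1[C@H](OCc2ccc(OC)cc2)C/C(C)=C/C[C@H](O[Si](C)(C)C(C)(C)C)/C(C)=C\[C@@H]1O
F7 | step 19 | 1β,10α-epoxy alcohol (1R,10R oxirane of 28) | O=C1C(=C)[C@@H]2[C@H](O)C[C@@]3(C)O[C@@H]3C[C@H](OC(=O)CC(C)C)/C(C)=C\[C@H]2O1
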